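## Plan

- **Retrosynthesis:** the O–C(CH3) bond of the oxygen bridge and the neighbouring C–Br bond are cut together (transannular bromoetherification), which leads back to (S)-1-(bromodimethylcyclohexyl)-4-methylcyclohex-3-en-1-ol. Next come C–CH3 (enol triflate), then the C–OH and the four C–H bonds of a p-quinol, i.e. a para-substituted phenol. In ring A (the bromodimethylcyclohexane) C–Br, the two C–CH3 and the enone are cut back to 4-(4-methoxyphenyl)cyclohexanone, which already holds the bond between the two rings.
- **Enabling feature:** the two bridgeheads are 1,4-carbons of one cyclohexane, the oxygen sits on the carbon that carries ring A, and Br on the CH next to the methyl bridgehead is anti to the bridge (endo). This is the mark of anti addition of Br+ and a tertiary OH across a 1-methylcyclohexene. The same 1,4 pattern (C–O at the ring junction, C=O para) is that of a p-quinol made from a phenol.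
- **Forward order:** ring A is present from the start and is finished first (enone, gem-dimethyl, equatorial Br). The anisole ring is then dearomatised to the second carbocycle. The oxygen bridge, and with it the brominated five-membered ring, is closed last.
- **Stereochemistry:** one chiral lithium amide differentiates α-protons twice (step 1 sets the ring A methine, step 10 the carbinol carbon). The ring A C–Br centre is relayed from the methine in a locked chair (step 6). The quaternary C–O and the C–Br centres of the bicycle are relayed from the carbinol carbon in one event (step 13).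

Key step: step 13

Assumption: the sense of induction of the chiral amide is taken from 4-tert-butylcyclohexanone, for which the (R,R)-amide gives the (S)-enol silane; on that basis the (S,S)-amide is used in steps 1 and 10, and the (R,R)-amide would be used instead if the sense proved opposite for these substrates.

## Route

Step 1
Reactants: 1 4-(4-methoxyphenyl)cyclohexan-1-one
Product: 2 {[(4R)-4-(4-methoxyphenyl)cyclohex-1-en-1-yl]oxy}trimethylsilane
Conditions: (S,S)-bis(1-phenylethyl)amine, n-BuLi, THF, −78 °C; TMSCl (in situ quench), −78 °C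
Reagents that add atoms: chlorotrimethylsilane, C[Si](C)(C)Cl
Why: Enantioselective deprotonation of a prochiral 4-substituted cyclohexanone with a C2-symmetric chiral lithium amide and in situ silylation (chiral-base desymmetrisation) removes one of the two enantiotopic axial α-protons of the chair with the aryl group equatorial, which turns C4 into the R stereocenter that becomes the ring A methine.

Step 2
Reactants: 2 {[(4R)-4-(4-methoxyphenyl)cyclohex-1-en-1-yl]oxy}trimethylsilane
Product: 3 (4R)-4-(4-methoxyphenyl)cyclohex-2-en-1-one
Conditions: Pd(OAc)2 (1.0 equiv), MeCN, rt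
Reagents that add atoms: none
Why: Saegusa–Ito oxidation (Pd(II) enolate, β-hydride elimination) places the enone double bond on the arm marked in step 1 without touching C4, and the enone, expected to be crystalline, offers a point to raise the enantiomeric purity.

Step 3
Reactants: 3 (4R)-4-(4-methoxyphenyl)cyclohex-2-en-1-one
Product: 7 (4R)-4-(4-methoxyphenyl)-6,6-dimethylcyclohex-2-en-1-one, via lithium dienolate 4 (not isolated), via monomethyl enone 5 (not isolated), via lithium dienolate 6 (not isolated)
Conditions: LDA (1.1 equiv), THF, −78 °C; MeI; then LDA (1.2 equiv), −78 °C; MeI, −78 → −20 °C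
Reagents that add atoms: iodomethane, CI
Why: Kinetic α′-deprotonation of a cyclohex-2-enone with LDA gives the cross-conjugated dienolate, which is C-methylated (enolate alkylation); run twice this puts the gem-dimethyl group on the arm away from the double bond, while the benzylic γ-proton at C4 should not be removed under kinetic control.

Step 4
Reactants: 7 (4R)-4-(4-methoxyphenyl)-6,6-dimethylcyclohex-2-en-1-one
Product: 9 (4S)-4-(4-methoxyphenyl)-6,6-dimethylcyclohex-1-en-1-yl trifluoromethanesulfonate, via lithium enolate 8 (not isolated)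
Conditions: L-Selectride, THF, −78 °C; PhNTf2, −78 °C → rt
Reagents that add atoms: N-phenylbis(trifluoromethanesulfonimide), O=S(=O)(N(c1ccccc1)S(=O)(=O)C(F)(F)F)C(F)(F)F
Why: L-Selectride adds hydride 1,4 to the β-unsubstituted enone, whose carbonyl is shielded by the neighbouring quaternary carbon, and PhNTf2 O-sulfonylates the regiodefined enolate (conjugate reduction–enolate trapping to an enol triflate); the descriptor at C4 changes only because the priorities change.

Step 5
Reactants: 9 (4S)-4-(4-methoxyphenyl)-6,6-dimethylcyclohex-1-en-1-yl trifluoromethanesulfonate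
Product: 10 1-[(1S)-4-bromo-5,5-dimethylcyclohex-3-en-1-yl]-4-methoxybenzene
Conditions: Ni(OAc)2·4H2O (10 mol %), cod, Zn (cat.), LiBr, DMA/THF, rt
Reagents that add atoms: lithium bromide, [Li+].[Br-]
Why: Nickel-catalysed halogenation of an enol triflate (oxidative addition, triflate–bromide exchange, C–Br reductive elimination) converts C–OTf into C–Br at the same carbon and leaves the anisole alone.

Step 6
Reactants: 10 1-[(1S)-4-bromo-5,5-dimethylcyclohex-3-en-1-yl]-4-methoxybenzene
Product: 11 1-[(1S,4S)-4-bromo-3,3-dimethylcyclohexyl]-4-methoxybenzene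
Conditions: Mn(dpm)3 (10 mol %), PhSiH3, t-BuOOH, i-PrOH, rt
Reagents that add atoms: none
Why: Metal-hydride hydrogen-atom-transfer hydrogenation, a radical hydrogenation that reduces alkenyl halides to alkyl halides without loss of halogen, adds H• to the CH end of the bromoalkene and should then deliver the second hydrogen to the α-bromo radical axially, anti to the axial methyl of the neighbouring quaternary carbon, in the chair that the aryl group locks (an axial aryl would be 1,3-diaxial to a methyl), so that Br becomes equatorial and trans to the aryl group (S at C–Br).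

Step 7
Reactants: 11 1-[(1S,4S)-4-bromo-3,3-dimethylcyclohexyl]-4-methoxybenzene
Product: 12 4-[(1S,4S)-4-bromo-3,3-dimethylcyclohexyl]phenol
Conditions: BBr3, CH2Cl2, −78 → 0 °C; H2O
Reagents that add atoms: none
Why: Lewis-acid cleavage of the aryl methyl ether (BBr3, SN2 at methyl) frees the phenol; the hindered secondary alkyl bromide is inert.

Step 8
Reactants: 12 4-[(1S,4S)-4-bromo-3,3-dimethylcyclohexyl]phenol
Product: 13 4-[(1S,4S)-4-bromo-3,3-dimethylcyclohexyl]-4-hydroxycyclohexa-2,5-dien-1-one
Conditions: PhI(OAc)2, MeCN/H2O, 0 °C
Reagents that add atoms: water, O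
Why: Hypervalent-iodine oxidative dearomatisation of a para-alkylphenol: the aryloxy-λ3-iodane is attacked by water at the substituted para carbon to give the p-quinol, which puts the tertiary hydroxyl on the carbon that carries ring A and leaves the carbonyl para to it; the new ring has a local mirror plane, so no stereocenter arises.

Step 9
Reactants: 13 4-[(1S,4S)-4-bromo-3,3-dimethylcyclohexyl]-4-hydroxycyclohexa-2,5-dien-1-one
Product: 14 4-[(1S,4S)-4-bromo-3,3-dimethylcyclohexyl]-4-hydroxycyclohexan-1-one
Conditions: H2 (1 atm), RhCl(PPh3)3 (5 mol %), PhH/EtOH, rt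
Reagents that add atoms: none
Why: Homogeneous hydrogenation with Wilkinson's catalyst saturates the two disubstituted enone double bonds without hydrogenolysis of the C–Br bond or of the tertiary allylic C–O bond.

Step 10
Reactants: 14 4-[(1S,4S)-4-bromo-3,3-dimethylcyclohexyl]-4-hydroxycyclohexan-1-one
Product: 15 trimethyl({(1S)-1-[(1S,4S)-4-bromo-3,3-dimethylcyclohexyl]-4-[(trimethylsilyl)oxy]cyclohex-3-en-1-yl}oxy)silane
Conditions: (S,S)-bis(1-phenylethyl)amine, n-BuLi (2.3 equiv of amide), THF, −78 °C; TMSCl (in situ, excess), −78 °C → rt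
Reagents that add atoms: chlorotrimethylsilane, C[Si](C)(C)Cl
Why: Second chiral-base desymmetrisation: the alkoxide is silylated in the flask and the amide removes one of the two diastereotopic axial α-protons of the chair with the cyclohexyl group equatorial and O axial, which places the enol double bond on one arm and thereby makes the carbinol carbon the S stereocenter, under reagent control because ring A is too remote to bias the choice.

Step 11
Reactants: 15 trimethyl({(1S)-1-[(1S,4S)-4-bromo-3,3-dimethylcyclohexyl]-4-[(trimethylsilyl)oxy]cyclohex-3-en-1-yl}oxy)silane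
Product: 17 (4S)-4-[(1S,4S)-4-bromo-3,3-dimethylcyclohexyl]-4-[(trimethylsilyl)oxy]cyclohex-1-en-1-yl trifluoromethanesulfonate, via lithium enolate 16 (not isolated)
Conditions: MeLi (1.05 equiv), THF, 0 °C; PhNTf2, −78 °C → rt
Reagents that add atoms: N-phenylbis(trifluoromethanesulfonimide), O=S(=O)(N(c1ccccc1)S(=O)(=O)C(F)(F)F)C(F)(F)F
Why: Methyllithium cleaves the enol silane to the regiodefined lithium enolate, which PhNTf2 converts into the enol triflate (enolate O-triflation); the tertiary silyl ether and the neopentyl-type secondary bromide should not react.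

Step 12
Reactants: 17 (4S)-4-[(1S,4S)-4-bromo-3,3-dimethylcyclohexyl]-4-[(trimethylsilyl)oxy]cyclohex-1-en-1-yl trifluoromethanesulfonate
Product: 19 (1S)-1-[(1S,4S)-4-bromo-3,3-dimethylcyclohexyl]-4-methylcyclohex-3-en-1-ol, via silyl ether 18 (not isolated)
Conditions: MeZnCl (2 equiv), Pd(PPh3)4 (5 mol %), THF, 50 °C; then K2CO3, MeOH, rt
Reagents that add atoms: chloro(methyl)zinc, C[Zn]Cl
Why: Negishi coupling of the enol triflate with methylzinc chloride gives the trisubstituted methyl alkene with the double bond in place (Pd(PPh3)4 does not insert into the unactivated secondary C–Br bond), and methanolysis removes the silyl helper.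

Step 13
Reactants: 19 (1S)-1-[(1S,4S)-4-bromo-3,3-dimethylcyclohexyl]-4-methylcyclohex-3-en-1-ol
Product: 20 (1R,2R,4S)-2-bromo-4-[(1S,4S)-4-bromo-3,3-dimethylcyclohexyl]-1-methyl-7-oxabicyclo[2.2.1]heptane
Conditions: NBS (1.1 equiv), CH2Cl2, 0 °C, dark
Reagents that add atoms: N-bromosuccinimide, O=C1CCC(=O)N1Br
Why: NBS transfers Br+ reversibly to the C3=C4 double bond of 19, and only the bromonium ion on the face opposite to the tertiary hydroxyl is opened productively, the C1 oxygen attacking the methyl-bearing C4 across the ring through a boat in which O is flagpole and the ring A substituent bowsprit, after which the oxonium loses its proton to succinimide anion. The closest known reaction type is the transannular bromoetherification (haloetherification with anti addition) of terpinen-4-ol-type 4-methylcyclohex-3-en-1-ols to 2-bromo-1,4-cineoles. The single O–C bond closes both five-membered rings of the bicycle at once: the brominated ring (O, C1, C2, C3, C4 of 19) in a 5-endo sense with regard to the bromonium C–C bond and the unbrominated ring (O, C1, C6, C5, C4) in a 5-exo sense, both enforced by the existing six-membered ring. The new quaternary C–O centre can only form with the bridge on the face of the hydroxyl, so it is fixed by the carbinol stereocenter of step 10, and the C–Br centre follows from anti opening, which puts Br endo (anti to the bridge) as in the target. The step needs Markovnikov regioselectivity and one bromonium face: the first is secured because only the tertiary carbon is within reach of the oxygen (attack at the secondary carbon would give an oxetane), the second because the wrong-face bromonium cannot be captured internally and reverts. Ring A with its secondary bromide is a spectator, and the pseudo-axial hydroxyl of the ground-state half-chair (large substituent pseudo-equatorial) is already placed for the closure.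

## Compound list

1 | 4-(4-methoxyphenyl)cyclohexan-1-one | O=C1CCC(CC1)c1ccc(OC)cc1 | starting material
2 | {[(4R)-4-(4-methoxyphenyl)cyclohex-1-en-1-yl]oxy}trimethylsilane | C[Si](C)(C)OC1=CC[C@H](c2ccc(OC)cc2)CC1 | intermediate
3 | (4R)-4-(4-methoxyphenyl)cyclohex-2-en-1-one | O=C1CC[C@@H](c2ccc(OC)cc2)C=C1 | intermediate
4 | lithium (4R)-4-(4-methoxyphenyl)cyclohexa-1,5-dien-1-olate | [Li]OC1=CC[C@@H](c2ccc(OC)cc2)C=C1 | intermediate (not isolated)
5 | (4R)-4-(4-methoxyphenyl)-6-methylcyclohex-2-en-1-one (C6 epimers) | O=C1C(C)C[C@@H](c2ccc(OC)cc2)C=C1 | intermediate (not isolated)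
6 | lithium (4R)-4-(4-methoxyphenyl)-2-methylcyclohexa-1,5-dien-1-olate | [Li]OC1=C(C)C[C@@H](c2ccc(OC)cc2)C=C1 | intermediate (not isolated)
7 | (4R)-4-(4-methoxyphenyl)-6,6-dimethylcyclohex-2-en-1-one | O=C1C(C)(C)C[C@@H](c2ccc(OC)cc2)C=C1 | intermediate
8 | lithium (4S)-4-(4-methoxyphenyl)-6,6-dimethylcyclohex-1-en-1-olate | CC1(C)C[C@@H](c2ccc(OC)cc2)CC=C1O[Li] | intermediate (not isolated)
9 | (4S)-4-(4-methoxyphenyl)-6,6-dimethylcyclohex-1-en-1-yl trifluoromethanesulfonate | CC1(C)C[C@@H](c2ccc(OC)cc2)CC=C1OS(=O)(=O)C(F)(F)F | intermediate
10 | 1-[(1S)-4-bromo-5,5-dimethylcyclohex-3-en-1-yl]-4-methoxybenzene | CC1(C)C[C@@H](c2ccc(OC)cc2)CC=C1Br | intermediate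
11 | 1-[(1S,4S)-4-bromo-3,3-dimethylcyclohexyl]-4-methoxybenzene | CC1(C)C[C@@H](c2ccc(OC)cc2)CC[C@@H]1Br | intermediate
12 | 4-[(1S,4S)-4-bromo-3,3-dimethylcyclohexyl]phenol | CC1(C)C[C@@H](c2ccc(O)cc2)CC[C@@H]1Br | intermediate
13 | 4-[(1S,4S)-4-bromo-3,3-dimethylcyclohexyl]-4-hydroxycyclohexa-2,5-dien-1-one | CC1(C)C[C@@H](C2(O)C=CC(=O)C=C2)CC[C@@H]1Br | intermediate
14 | 4-[(1S,4S)-4-bromo-3,3-dimethylcyclohexyl]-4-hydroxycyclohexan-1-one | CC1(C)C[C@@H](C2(O)CCC(=O)CC2)CC[C@@H]1Br | intermediate
15 | trimethyl({(1S)-1-[(1S,4S)-4-bromo-3,3-dimethylcyclohexyl]-4-[(trimethylsilyl)oxy]cyclohex-3-en-1-yl}oxy)silane | CC1(C)C[C@@H]([C@]2(O[Si](C)(C)C)CCC(O[Si](C)(C)C)=CC2)CC[C@@H]1Br | intermediate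
16 | lithium (4S)-4-[(1S,4S)-4-bromo-3,3-dimethylcyclohexyl]-4-[(trimethylsilyl)oxy]cyclohex-1-en-1-olate | CC1(C)C[C@@H]([C@]2(O[Si](C)(C)C)CCC(O[Li])=CC2)CC[C@@H]1Br | intermediate (not isolated)
17 | (4S)-4-[(1S,4S)-4-bromo-3,3-dimethylcyclohexyl]-4-[(trimethylsilyl)oxy]cyclohex-1-en-1-yl trifluoromethanesulfonate | CC1(C)C[C@@H]([C@]2(O[Si](C)(C)C)CCC(OS(=O)(=O)C(F)(F)F)=CC2)CC[C@@H]1Br | intermediate
18 | ({(1S)-1-[(1S,4S)-4-bromo-3,3-dimethylcyclohexyl]-4-methylcyclohex-3-en-1-yl}oxy)trimethylsilane | CC1(C)C[C@@H]([C@]2(O[Si](C)(C)C)CCC(C)=CC2)CC[C@@H]1Br | intermediate (not isolated)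
19 | (1S)-1-[(1S,4S)-4-bromo-3,3-dimethylcyclohexyl]-4-methylcyclohex-3-en-1-ol | CC1(C)C[C@@H]([C@]2(O)CCC(C)=CC2)CC[C@@H]1Br | intermediate
20 | (1R,2R,4S)-2-bromo-4-[(1S,4S)-4-bromo-3,3-dimethylcyclohexyl]-1-methyl-7-oxabicyclo[2.2.1]heptane | CC1(C)C[C@@H]([C@@]23CC[C@@](C)(O2)[C@H](Br)C3)CC[C@@H]1Br | target

## Step count and risks

Total step count: 13. Longest linear sequence: 13 steps (the route is fully linear from 1).

**Step 6.** The hydrogen atom may be delivered to the α-bromo radical from the equatorial side (poor facial selectivity, giving the cis bromide). Bromine may also be lost by over-reduction, or the benzylic methine may be epimerised by hydrogen abstraction. The fallback sets out from 7 and avoids the radical step. Hydrogenation of the enone double bond (H2, Pd/C, EtOAc) should give (4S)-4-(4-methoxyphenyl)-2,2-dimethylcyclohexan-1-one F1. L-Selectride, which attacks the aryl-locked chair from the equatorial side, should give the axial alcohol (1R,4S)-4-(4-methoxyphenyl)-2,2-dimethylcyclohexan-1-ol F2. Appel bromination (PPh3, CBr4, CH2Cl2) with inversion then comes back to the route at 11. Elimination is expected to compete at this neopentyl-type centre, which is why this is the second choice.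

**Step 10.** The amide may fail to discriminate the two diastereotopic α-methylene groups well enough, for example because the lithium alkoxide disturbs the amide aggregate, and the resulting carbinol epimers would be hard to separate later. The fallback sets out from 13 and sets the same centre enzymatically. An ene-reductase of the Old Yellow Enzyme family (NADPH recycled with glucose and glucose dehydrogenase, buffer, 30 °C), chosen by screening for the required arm, reduces one of the two diastereotopic enone double bonds to (4R)-4-[(1S,4S)-4-bromo-3,3-dimethylcyclohexyl]-4-hydroxycyclohex-2-en-1-one F3. L-Selectride (2.2 equiv) reduces the remaining enone 1,4 and PhNTf2 traps the enolate as (4S)-4-[(1S,4S)-4-bromo-3,3-dimethylcyclohexyl]-4-hydroxycyclohex-1-en-1-yl trifluoromethanesulfonate F4; the tertiary lithium alkoxide should be too hindered to be sulfonylated at −78 °C. Negishi methylation (MeZnCl in excess, Pd(PPh3)4) comes back to the route at 19.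

**Step 3.** The kinetic dienolate may equilibrate to the extended dienolate by loss of the benzylic γ-proton, which would erode the configuration at C4 and open γ-methylation. The fallback sets out from 1 and never passes through an enone. The (R,R)-amide with TMSCl gives the antipodal enol silane {[(4S)-4-(4-methoxyphenyl)cyclohex-1-en-1-yl]oxy}trimethylsilane F5. MeLi then MeI gives (4S)-4-(4-methoxyphenyl)-2-methylcyclohexan-1-one F6 by regiospecific enolate methylation. TMSCl, NaI and Et3N in MeCN give the thermodynamic enol silane {[(4S)-4-(4-methoxyphenyl)-2-methylcyclohex-1-en-1-yl]oxy}trimethylsilane F7. MeLi then MeI gives the ketone F1 already described under step 6. KHMDS then PhNTf2, which can enolise only toward the CH2 side, comes back to the route at 9.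

## Further compounds

F1 | step 6 | (4S)-4-(4-methoxyphenyl)-2,2-dimethylcyclohexan-1-one | CC1(C)C[C@@H](c2ccc(OC)cc2)CCC1=O
F2 | step 6 | (1R,4S)-4-(4-methoxyphenyl)-2,2-dimethylcyclohexan-1-ol | CC1(C)C[C@@H](c2ccc(OC)cc2)CC[C@H]1O
F3 | step 10 | (4R)-4-[(1S,4S)-4-bromo-3,3-dimethylcyclohexyl]-4-hydroxycyclohex-2-en-1-one | CC1(C)C[C@@H]([C@]2(O)CCC(=O)C=C2)CC[C@@H]1Br
F4 | step 10 | (4S)-4-[(1S,4S)-4-bromo-3,3-dimethylcyclohexyl]-4-hydroxycyclohex-1-en-1-yl trifluoromethanesulfonate | CC1(C)C[C@@H]([C@]2(O)CCC(OS(=O)(=O)C(F)(F)F)=CC2)CC[C@@H]1Br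
F5 | step 3 | {[(4S)-4-(4-methoxyphenyl)cyclohex-1-en-1-yl]oxy}trimethylsilane | C[Si](C)(C)OC1=CC[C@@H](c2ccc(OC)cc2)CC1
F6 | step 3 | (4S)-4-(4-methoxyphenyl)-2-methylcyclohexan-1-one (C2 epimers) | CC1C[C@@H](c2ccc(OC)cc2)CCC1=O
F7 | step 3 | {[(4S)-4-(4-methoxyphenyl)-2-methylcyclohex-1-en-1-yl]oxy}trimethylsilane | C[Si](C)(C)OC1=C(C)C[C@@H](c2ccc(OC)cc2)CC1
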